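**Plan**

1. Retrosynthesis first cuts the two C–C bonds of one [4+2] event: CMe2 carbon to the methyl-bearing bridgehead, and ring-fusion CH to the carbinol bridgehead. This opens the oxolane and the bicyclo[2.2.2]octenone together and leaves a flavanone-derived 6-methyl-6-(prenyloxy)cyclohexa-2,4-dienone.
2. The feature that allows this: the oxolane oxygen sits on the methyl-bearing carbon α to the bridging ketone, its O–CH2–CH–CMe2 chain spans to the neighbouring two-carbon bridge, and the third bridge is an enol-ether C=C. This is the imprint of a prenyl ether of an o-quinol that has added across its own 2,4-dienone.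
3. Further cuts: the tertiary C–O(prenyl) bond (alkoxylative dearomatization of a phenol), the pyranone C2–phenyl bond (1,4-addition to a chromone), the chromone C2 carbon, and the two aryl C–CH3 bonds.
4. Forward order: hexasubstituted arene (ring A) from phloroacetophenone, then the pyranone ring as a chromone, then phenyl to give the (R)-flavanone, then dearomatization with prenyl alcohol; the intramolecular Diels–Alder reaction closes the oxolane and the second carbocycle last.
5. Stereochemistry: the pyranone CHPh centre comes from a ligand-controlled rhodium-catalysed 1,4-addition; the O,Me-bearing quaternary carbon from a chiral aryl-λ3-iodane (reagent control, since the remote CHPh centre gives no bias); the ring-fusion CH and both bridgeheads from the tether in the cycloaddition.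

Key step: step 7

Remark (assumption on the chemistry): the sense of induction of the chiral ligand is assigned by analogy, the (R)-bisphosphine being taken to give the (2R)-flavanone; if a pilot run shows the opposite sense, the antipodal ligand is used. The iodane enantiomer that leads to the (6S)-dienone is assigned by a pilot run.
Locants of the intermediates follow chroman-4-one numbering (O1, C2, C3, C4, C4a, C5–C8, C8a).

**Step 1**
Reactants: 1 2',4',6'-trihydroxyacetophenone; 2 iodomethane
Product: 3 2',4',6'-trihydroxy-3',5'-dimethylacetophenone
Conditions: NaOMe (3 equiv), MeI (2.1 equiv), MeOH, 0 °C to reflux; aq. HCl work-up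
Reagents that add atoms: iodomethane, CI
Why: In methanolic methoxide the phloroglucinol-type phenoxide reacts as a carbon nucleophile at its two free ring positions, each flanked by two oxygens, so two equivalents of iodomethane give the 3',5'-dimethyl ketone (C-alkylation of a polyphenol, with the stoichiometry held to two equivalents to limit a third, dearomatizing methylation); no stereocenter is formed.

**Step 2**
Reactants: 3 2',4',6'-trihydroxy-3',5'-dimethylacetophenone; 4 benzyl bromide
Product: 5 2',4'-bis(benzyloxy)-6'-hydroxy-3',5'-dimethylacetophenone
Conditions: BnBr (2.05 equiv), K2CO3, acetone, 50 °C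
Reagents that add atoms: benzyl bromide, BrCc1ccccc1
Why: Williamson etherification at the para-OH and at one ortho-OH, the second ortho-OH being held back by its hydrogen bond to the acetyl carbonyl and kept free for the pyranone closure; no stereocenter is formed.

**Step 3**
Reactants: 5 2',4'-bis(benzyloxy)-6'-hydroxy-3',5'-dimethylacetophenone; 6 N,N-dimethylformamide dimethyl acetal
Product: 8 5,7-bis(benzyloxy)-6,8-dimethyl-4H-chromen-4-one, via enaminone 7 (not isolated)
Conditions: Me2NCH(OMe)2, PhMe, 100 °C; then conc. HCl, CH2Cl2, rt
Reagents that add atoms: N,N-dimethylformamide dimethyl acetal, COC(OC)N(C)C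
Why: Condensation of the methyl ketone with the amide acetal gives the β-(dimethylamino)enone, and acid then lets the chelated phenol add to the β-carbon with loss of dimethylamine (enaminone route to chromones); no stereocenter is formed.

**Step 4**
Reactants: 8 5,7-bis(benzyloxy)-6,8-dimethyl-4H-chromen-4-one; 9 phenylboronic acid
Product: 10 (2R)-5,7-bis(benzyloxy)-6,8-dimethyl-2-phenylchroman-4-one
Conditions: PhB(OH)2 (2 equiv), [Rh(OH)(cod)]2 (3 mol %), (R)-MeO-F12-BIPHEP (6.5 mol %), PhMe/H2O (10:1), 40 °C
Reagents that add atoms: phenylboronic acid, OB(O)c1ccccc1
Why: Hayashi–Miyaura asymmetric 1,4-addition: the phenylrhodium species formed by transmetalation inserts the chromone C2=C3 bond on the enantioface selected by the electron-poor biaryl bisphosphine and the resulting oxa-π-allylrhodium is protonated by water, which sets C2 as (R).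

**Step 5**
Reactants: 10 (2R)-5,7-bis(benzyloxy)-6,8-dimethyl-2-phenylchroman-4-one
Product: 11 (2R)-5,7-dihydroxy-6,8-dimethyl-2-phenylchroman-4-one
Conditions: H2 (1 atm), 10% Pd/C, EtOAc, rt
Reagents that add atoms: none
Why: Hydrogenolysis of the two aryl benzyl ethers over palladium under neutral conditions, which is faster than cleavage of the cyclic benzylic C2–O bond and leaves the base-labile C2 centre untouched.

**Step 6**
Reactants: 11 (2R)-5,7-dihydroxy-6,8-dimethyl-2-phenylchroman-4-one; 12 3-methylbut-2-en-1-ol
Product: 13 (2R,6S)-5-hydroxy-6,8-dimethyl-6-[(3-methylbut-2-en-1-yl)oxy]-2-phenyl-2,3-dihydro-4H-chromene-4,7(6H)-dione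
Conditions: C2-symmetric 2,6-bis[1-(mesitylcarbamoyl)ethoxy]phenyl-λ3-iodanediyl diacetate (1.05 equiv, as the single enantiomer that leads to 13), 12 (10 equiv), CH2Cl2, −40 to −10 °C; pH 7 buffer work-up, fast chromatography
Reagents that add atoms: 3-methylbut-2-en-1-ol, CC(C)=CCO
Why: Proposed new method: the C–O bond is made by the known oxidative alkoxylation of a phenol with a diacetoxy-λ3-iodane in the presence of an allylic alcohol (o-quinol ether formation, as in masked o-benzoquinone chemistry), but control of the attacked face by a chiral aryl-λ3-iodane with an external alcohol has no precedent; the free, non-chelated 7-OH exchanges onto iodine, the alcohol then displaces the aryliodanyl group by attack at the ortho carbon C6 while iodine is still bound (associative path), and the two lactamide arms folded over the iodine centre shield one face of that carbon, as they do in the known enantioselective spirolactonization and spiroketalization of phenols with tethered nucleophiles and in asymmetric hydroxylative phenol dearomatization, so that with the appropriate iodane enantiomer the (6S) epimer should dominate irrespective of the remote C2 centre; of the two methyl-bearing ortho carbons only attack at C6 leaves the hydrogen-bonded C5(OH)=C4a–C4=O enolone conjugated, which gives at best a modest preference, and the C8 isomer and the (6R) epimer are removed at this stage.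

**Step 7**
Reactants: 13 (2R,6S)-5-hydroxy-6,8-dimethyl-6-[(3-methylbut-2-en-1-yl)oxy]-2-phenyl-2,3-dihydro-4H-chromene-4,7(6H)-dione
Product: 14 CNP0322161.2 (the target)
Conditions: PhMe (0.01 M, degassed), BHT (5 mol %), 100 °C, sealed tube
Reagents that add atoms: none
Why: Thermal intramolecular Diels–Alder reaction: the dienone carbons C8=C8a–C4a=C5 act as the diene and the prenyl C=C held on the C6 oxygen as the dienophile, so the C5–CH and C8–CMe2 bonds form in one concerted, asynchronous step and C4a=C8a is left as the new enol-ether double bond. The closest known reaction type is the cycloaddition of masked o-benzoquinones and o-quinol derivatives that carry an O-alkenyl or O-acryloyl group on the sp3 carbon, which gives oxa-bridged bicyclo[2.2.2]octenones in the same way. The oxolane closes by the bond from the diene terminus next to the tether carbon to the proximal alkene carbon (fused five-membered mode, the only one a three-atom O–CH2–CH tether allows), and the second carbocycle of the bicyclo[2.2.2]octenone closes by the bond from the distal CMe2 carbon to the methyl-bearing diene terminus. The tether forces the alkene onto the diene face that carries the C6 oxygen, so the (6S) centre alone fixes the ring-fusion CH and both bridgeheads, while C2 of the pyranone takes no part. The step needs the C7-keto/C5-enol tautomer to react in preference to the C5-keto/C7-enol tautomer (which would add across C7 and C4a); this is secured by the chelated 5-OH···O=C4 enolone, which is the dominant tautomer and whose transition state keeps the vinylogous ester O1–C8a=C4a–C4=O conjugated, while dimerization is blocked because both diene termini are fully substituted and neutral, base-free conditions keep the pyranone from opening.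

**Compound list**

1 | 2',4',6'-trihydroxyacetophenone | CC(=O)c1c(O)cc(O)cc1O | starting material
2 | iodomethane | CI | starting material
3 | 2',4',6'-trihydroxy-3',5'-dimethylacetophenone | CC(=O)c1c(O)c(C)c(O)c(C)c1O | intermediate
4 | benzyl bromide | BrCc1ccccc1 | starting material
5 | 2',4'-bis(benzyloxy)-6'-hydroxy-3',5'-dimethylacetophenone | CC(=O)c1c(O)c(C)c(OCc2ccccc2)c(C)c1OCc1ccccc1 | intermediate
6 | N,N-dimethylformamide dimethyl acetal | COC(OC)N(C)C | starting material
7 | (E)-1-[2,4-bis(benzyloxy)-6-hydroxy-3,5-dimethylphenyl]-3-(dimethylamino)prop-2-en-1-one (enaminone) | CN(C)/C=C/C(=O)c1c(O)c(C)c(OCc2ccccc2)c(C)c1OCc1ccccc1 | intermediate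
8 | 5,7-bis(benzyloxy)-6,8-dimethyl-4H-chromen-4-one | O=c1ccoc2c(C)c(OCc3ccccc3)c(C)c(OCc3ccccc3)c12 | intermediate
9 | phenylboronic acid | OB(O)c1ccccc1 | starting material
10 | (2R)-5,7-bis(benzyloxy)-6,8-dimethyl-2-phenylchroman-4-one | O=C1C[C@H](c2ccccc2)Oc2c(C)c(OCc3ccccc3)c(C)c(OCc3ccccc3)c12 | intermediate
11 | (2R)-5,7-dihydroxy-6,8-dimethyl-2-phenylchroman-4-one, the (R)-flavanone | O=C1C[C@H](c2ccccc2)Oc2c(C)c(O)c(C)c(O)c12 | intermediate
12 | 3-methylbut-2-en-1-ol (prenyl alcohol) | CC(C)=CCO | starting material
13 | (2R,6S)-5-hydroxy-6,8-dimethyl-6-[(3-methylbut-2-en-1-yl)oxy]-2-phenyl-2,3-dihydro-4H-chromene-4,7(6H)-dione (o-quinol prenyl ether) | CC(C)=CCO[C@]1(C)C(=O)C(C)=C2O[C@@H](c3ccccc3)CC(=O)C2=C1O | intermediate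
14 | CNP0322161.2: bicyclo[2.2.2]octenone whose enol-ether bridge is fused to a 2-phenyl-2,3-dihydropyran-4-one (CHPh R); methyl bridgehead (R), carbinol bridgehead (R), ketone bridge carrying the methyl- and oxygen-bearing carbon (S), and a CMe2–CH bridge whose CH (R) is tied through CH2–O to that carbon as an oxolane | CC1(C)[C@@H]2CO[C@]3(C)C(=O)[C@@]1(C)C1=C(C(=O)C[C@H](c4ccccc4)O1)[C@]23O | target

**Step count**

Total steps: 7. Longest linear sequence: 7 steps (1 to 14).

**Steps most likely to fail**

Step 6 (proposed new method). What may go wrong: poor discrimination of the two faces of C6 because the alcohol is not tethered to the reagent, attack of the alcohol at the other methyl-bearing ortho carbon (C8), and capture of acetate in place of the alcohol. Fallback, setting out from 11 and coming back at 13: reagent control is given up for separation and recycle. Compound 11 is oxidized with PhI(OAc)2 in CH2Cl2 and 3-methylbut-2-en-1-ol at −20 °C, the achiral alkoxylative dearomatization known from masked o-benzoquinone chemistry. With no control element this should give 13 together with its C6 epimer, (2R,6R)-5-hydroxy-6,8-dimethyl-6-[(3-methylbut-2-en-1-yl)oxy]-2-phenyl-2,3-dihydro-4H-chromene-4,7(6H)-dione F1. The two are separated by chromatography, and F1 is returned to 11 by reductive rearomatization with Zn dust in AcOH and resubmitted.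

Step 7. What may go wrong: slow bond formation between two fully substituted carbons, which gives time for retro-ene loss of the prenyl group as the enal with rearomatization, for cycloaddition through the other enol tautomer, or for opening and re-closure of the pyranone that would erode C2. Fallback, setting out from 11 and coming back at 14: the tether is raised to the ester oxidation level so that the dienophile is an electron-poor acrylate. Wessely-type oxidation of 11 with the iodane of step 6 (whichever enantiomer delivers the drawn epimer) in the presence of 3-methylbut-2-enoic acid should give the o-quinol ester (2R,6S)-5-hydroxy-6,8-dimethyl-4,7-dioxo-2-phenyl-3,4,6,7-tetrahydro-2H-chromen-6-yl 3-methylbut-2-enoate F2. Heating F2 in toluene should give, by the same intramolecular Diels–Alder mode, the γ-lactone analogue of the target F3. Reduction with i-Bu2AlH at −78 °C to the lactol F4, followed by ionic reduction with Et3SiH and BF3·OEt2, then turns the lactone carbonyl into the oxolane CH2 and gives 14. The bridging ketone, flanked by two quaternary carbons, is expected to be spared.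

Step 4. What may go wrong: sluggish insertion into an electron-rich chromone with a peri benzyloxy group, so that protodeboronation of the boronic acid outruns addition, or lower enantioselectivity than with simple chromones. Fallback, setting out from 5 and coming back at 10: Claisen–Schmidt condensation of 5 with benzaldehyde (KOH, EtOH) gives the chalcone (E)-1-[2,4-bis(benzyloxy)-6-hydroxy-3,5-dimethylphenyl]-3-phenylprop-2-en-1-one F5. NaOAc in refluxing EtOH closes it by oxa-Michael addition to racemic 5,7-bis(benzyloxy)-6,8-dimethyl-2-phenylchroman-4-one F6. Preparative HPLC on a chiral stationary phase delivers 10, and the (2S)-5,7-bis(benzyloxy)-6,8-dimethyl-2-phenylchroman-4-one F7 is racemized through F5 under the same NaOAc conditions and recycled.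

**Further compounds**

F1 | step 6 | (2R,6R)-5-hydroxy-6,8-dimethyl-6-[(3-methylbut-2-en-1-yl)oxy]-2-phenyl-2,3-dihydro-4H-chromene-4,7(6H)-dione | CC(C)=CCO[C@@]1(C)C(=O)C(C)=C2O[C@@H](c3ccccc3)CC(=O)C2=C1O
F2 | step 7 | (2R,6S)-5-hydroxy-6,8-dimethyl-4,7-dioxo-2-phenyl-3,4,6,7-tetrahydro-2H-chromen-6-yl 3-methylbut-2-enoate | CC(C)=CC(=O)O[C@]1(C)C(=O)C(C)=C2O[C@@H](c3ccccc3)CC(=O)C2=C1O
F3 | step 7 | γ-lactone analogue of the target (oxolane CH2 replaced by C=O) | CC1(C)[C@@H]2C(=O)O[C@]3(C)C(=O)[C@@]1(C)C1=C(C(=O)C[C@H](c4ccccc4)O1)[C@]23O
F4 | step 7 | lactol from F3 (mixture at the hemiacetal carbon) | CC1(C)[C@@H]2C(O)O[C@]3(C)C(=O)[C@@]1(C)C1=C(C(=O)C[C@H](c4ccccc4)O1)[C@]23O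
F5 | step 4 | (E)-1-[2,4-bis(benzyloxy)-6-hydroxy-3,5-dimethylphenyl]-3-phenylprop-2-en-1-one | O=C(/C=C/c1ccccc1)c1c(O)c(C)c(OCc2ccccc2)c(C)c1OCc1ccccc1
F6 | step 4 | racemic 5,7-bis(benzyloxy)-6,8-dimethyl-2-phenylchroman-4-one | O=C1CC(c2ccccc2)Oc2c(C)c(OCc3ccccc3)c(C)c(OCc3ccccc3)c12
F7 | step 4 | (2S)-5,7-bis(benzyloxy)-6,8-dimethyl-2-phenylchroman-4-one | O=C1C[C@@H](c2ccccc2)Oc2c(C)c(OCc3ccccc3)c(C)c(OCc3ccccc3)c12
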